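**Retrosynthetic overview**
1. Target 16 ⇐ enol ester 15 (Schenck ene reaction on the 4-methylpent-3-enyl chain, last step) ⇐ alkyne 13 (Z-selective addition of 3-methylbut-2-enoic acid).
2. 13 ⇐ 9: the CH2OH group by Morita–Baylis–Hillman reaction; the 2-oxopropyl group by Stetter addition of acetaldehyde to the 7-methylene enone 10, C7 being set on protonation.
3. Only ring (cycloheptenone 9): closed at C2=C3 by intramolecular Horner–Wadsworth–Emmons reaction of the keto-phosphonate aldehyde 7.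
4. C5–C6 bond with the quaternary C5 and the C6 stereocentre: carbene-catalysed homoenolate addition of neral 4 to ynenone 3, released as the methyl ester 5.
5. 3 ⇐ mono-olefination of bis-phosphonate 2 with silylpropynal 1.

Assumption: 1, 2 and geometrically pure neral 4 are taken as purchasable, and the (5aS,10bR) triazolium salt is assumed to give the (3S,4S) series (its mirror image is used if the sense proves opposite).

Ring numbering used in the names: C1 = ring C=O, C2=C3 = enone, C5 = quaternary carbon, C6 = CH bearing the alkyne/enol ester, C7 = CH bearing the 2-oxopropyl group.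

**Step 1**
Reactants: 1 3-(trimethylsilyl)prop-2-ynal; 2 tetraethyl (2-oxopropane-1,3-diyl)bis(phosphonate)
Product: 3 diethyl [(3E)-2-oxo-6-(trimethylsilyl)hex-3-en-5-yn-1-yl]phosphonate
Conditions: 2 (1.3 equiv), NaH (1.3 equiv), THF, 0 °C; then 1, 0 → 25 °C
Reagents that add atoms: none
Why: Horner–Wadsworth–Emmons olefination of the keto-phosphonate anion gives the (E)-enone, and using the bis-phosphonate in excess stops the reaction at mono-olefination so that one phosphonate is kept for the later ring closure.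

**Step 2**
Reactants: 3 diethyl [(3E)-2-oxo-6-(trimethylsilyl)hex-3-en-5-yn-1-yl]phosphonate; 4 neral, (2Z)-3,7-dimethylocta-2,6-dienal
Product: 5 methyl (3S,4S)-7-(diethoxyphosphoryl)-3-methyl-3-(4-methylpent-3-en-1-yl)-6-oxo-4-[(trimethylsilyl)ethynyl]heptanoate
Conditions: 4 (1.5 equiv), (5aS,10bR)-2-(2,4,6-trimethylphenyl)-5a,10b-dihydro-4H,6H-indeno[2,1-b][1,2,4]triazolo[4,3-d][1,4]oxazin-2-ium chloride (10 mol%), i-Pr2NEt (20 mol%), MeOH (3 equiv), THF, 25 °C
Reagents that add atoms: methanol, CO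
Why: Proposed new method: the Breslow intermediate formed from neral and the chiral triazolylidene adds to the ketone of 3 (cross-benzoin) and the resulting 1,5-dien-3-olate undergoes a boat oxy-Cope shift that joins C3 of neral to the enone β-carbon, so that the (Z)-enal and (E)-enone geometries fix the relative configuration (methyl and alkynyl on the same side) and the aminoindanol triazolium fixes the absolute configuration of the new quaternary and propargylic centres, after which methanol cleaves the acyl azolium to the ester; the closest known reaction type is the carbene-catalysed homoenolate addition of β-monosubstituted enals to enones and nitroalkenes, which has not been shown for a β,β-dialkyl enal forming a quaternary centre.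

**Step 3**
Reactants: 5 methyl (3S,4S)-7-(diethoxyphosphoryl)-3-methyl-3-(4-methylpent-3-en-1-yl)-6-oxo-4-[(trimethylsilyl)ethynyl]heptanoate
Product: 7 diethyl [(4S,5S)-5-methyl-5-(4-methylpent-3-en-1-yl)-2,7-dioxo-4-[(trimethylsilyl)ethynyl]heptyl]phosphonate, via sodium phosphonate enolate 6 (not isolated)
Conditions: NaH (1.05 equiv), THF, 0 °C; i-Bu2AlH (1.2 equiv), −78 °C; AcOH, then aq. Rochelle salt
Reagents that add atoms: none
Why: Deprotonation masks the β-keto-phosphonate as its enolate, which hydride does not attack, so i-Bu2AlH reduces only the methyl ester to the aldehyde level through a tetrahedral aluminate that is stable at −78 °C (chemoselective partial ester reduction).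

**Step 4**
Reactants: 7 diethyl [(4S,5S)-5-methyl-5-(4-methylpent-3-en-1-yl)-2,7-dioxo-4-[(trimethylsilyl)ethynyl]heptyl]phosphonate
Product: 9 (5S,6S)-6-ethynyl-5-methyl-5-(4-methylpent-3-en-1-yl)cyclohept-2-en-1-one, via silylalkyne cycloheptenone 8 (not isolated)
Conditions: K2CO3, 18-crown-6, PhMe (0.005 M), 60 °C; then MeOH, 25 °C
Reagents that add atoms: none
Why: Intramolecular Horner–Wadsworth–Emmons olefination under high dilution closes the seven-membered ring as the cis-enone, helped by the gem-disubstituted C5, and methanolic carbonate then removes the alkynyl silane without touching a stereocentre.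

**Step 5**
Reactants: 9 (5S,6S)-6-ethynyl-5-methyl-5-(4-methylpent-3-en-1-yl)cyclohept-2-en-1-one
Product: 10 (5S,6S)-6-ethynyl-5-methyl-7-methylidene-5-(4-methylpent-3-en-1-yl)cyclohept-2-en-1-one
Conditions: (CH2O)n, i-Pr2NH2+ CF3CO2− (1 equiv), CF3CO2H (10 mol%), THF, 65 °C; used at once
Reagents that add atoms: formaldehyde (from paraformaldehyde), C=O
Why: Ammonium-salt-mediated Mannich condensation and elimination (α-methylenation) can only take place at C7, the sole enolisable α-position of the enone.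

**Step 6**
Reactants: 10 (5S,6S)-6-ethynyl-5-methyl-7-methylidene-5-(4-methylpent-3-en-1-yl)cyclohept-2-en-1-one; 11 acetaldehyde
Product: 12 (5S,6S,7R)-6-ethynyl-5-methyl-5-(4-methylpent-3-en-1-yl)-7-(2-oxopropyl)cyclohept-2-en-1-one
Conditions: 11 (5 equiv), 3-benzyl-5-(2-hydroxyethyl)-4-methylthiazolium chloride (20 mol%), Et3N (20 mol%), THF, 25 °C
Reagents that add atoms: none
Why: Stetter reaction, in which the thiazolium-derived acyl anion equivalent of acetaldehyde adds to the unhindered exocyclic methylene and the resulting enol is protonated at C7 under kinetic control from the face opposite the C6 ethynyl and C5 methyl groups, placing the 2-oxopropyl chain cis to the ethynyl group (7R).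

**Step 7**
Reactants: 12 (5S,6S,7R)-6-ethynyl-5-methyl-5-(4-methylpent-3-en-1-yl)-7-(2-oxopropyl)cyclohept-2-en-1-one
Product: 13 (5S,6S,7R)-6-ethynyl-2-(hydroxymethyl)-5-methyl-5-(4-methylpent-3-en-1-yl)-7-(2-oxopropyl)cyclohept-2-en-1-one
Conditions: 37% aq. HCHO (3 equiv), 4-(dimethylamino)pyridine (20 mol%), THF–H2O, 25 °C
Reagents that add atoms: formaldehyde, C=O
Why: Morita–Baylis–Hillman hydroxymethylation, in which the nucleophilic amine adds reversibly only to the enone β-carbon and the weakly basic medium does not enolise C7.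

**Step 8**
Reactants: 13 (5S,6S,7R)-6-ethynyl-2-(hydroxymethyl)-5-methyl-5-(4-methylpent-3-en-1-yl)-7-(2-oxopropyl)cyclohept-2-en-1-one; 14 3-methylbut-2-enoic acid
Product: 15 (5S,6S,7R)-2-(hydroxymethyl)-5-methyl-5-(4-methylpent-3-en-1-yl)-6-[(Z)-2-(3-methylbut-2-enoyloxy)ethenyl]-7-(2-oxopropyl)cyclohept-2-en-1-one
Conditions: 14 (1.2 equiv), Ru(η3-2-methylallyl)2(Ph2P(CH2)4PPh2) (2 mol%), PhMe, 45 °C
Reagents that add atoms: none
Why: Ruthenium-catalysed anti-Markovnikov addition of the carboxylic acid to the terminal alkyne, which with this diphosphine catalyst gives the (Z)-enol ester.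

**Step 9**
Reactants: 15 (5S,6S,7R)-2-(hydroxymethyl)-5-methyl-5-(4-methylpent-3-en-1-yl)-6-[(Z)-2-(3-methylbut-2-enoyloxy)ethenyl]-7-(2-oxopropyl)cyclohept-2-en-1-one
Product: 16 (5S,6S,7R)-5-[(2E)-4-hydroperoxy-4-methylpent-2-en-1-yl]-2-(hydroxymethyl)-5-methyl-6-[(Z)-2-(3-methylbut-2-enoyloxy)ethenyl]-7-(2-oxopropyl)cyclohept-2-en-1-one (CNP0283385.3)
Conditions: O2, tetraphenylporphyrin (1 mol%), visible light, CH2Cl2, 0 °C
Reagents that add atoms: dioxygen, O=O
Why: Schenck ene reaction, in which singlet oxygen attacks only the electron-rich trisubstituted alkene and shifts the double bond to give the (E)-tertiary allylic hydroperoxide, the regioisomeric secondary hydroperoxide (expected in similar amount) being removed by chromatography.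

**Compound list**
1 | 3-(trimethylsilyl)prop-2-ynal | C[Si](C)(C)C#CC=O | starting material
2 | tetraethyl (2-oxopropane-1,3-diyl)bis(phosphonate) | CCOP(=O)(OCC)CC(=O)CP(=O)(OCC)OCC | starting material
3 | diethyl [(3E)-2-oxo-6-(trimethylsilyl)hex-3-en-5-yn-1-yl]phosphonate | CCOP(=O)(OCC)CC(=O)/C=C/C#C[Si](C)(C)C | intermediate
4 | neral, (2Z)-3,7-dimethylocta-2,6-dienal | CC(C)=CCC/C(C)=C\C=O | starting material
5 | methyl (3S,4S)-7-(diethoxyphosphoryl)-3-methyl-3-(4-methylpent-3-en-1-yl)-6-oxo-4-[(trimethylsilyl)ethynyl]heptanoate | COC(=O)C[C@](C)(CCC=C(C)C)[C@@H](C#C[Si](C)(C)C)CC(=O)CP(=O)(OCC)OCC | intermediate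
6 | sodium enolate of keto-phosphonate 5 (not isolated) | [Na+].COC(=O)C[C@](C)(CCC=C(C)C)[C@@H](C#C[Si](C)(C)C)CC([O-])=CP(=O)(OCC)OCC | intermediate
7 | diethyl [(4S,5S)-5-methyl-5-(4-methylpent-3-en-1-yl)-2,7-dioxo-4-[(trimethylsilyl)ethynyl]heptyl]phosphonate | O=CC[C@](C)(CCC=C(C)C)[C@@H](C#C[Si](C)(C)C)CC(=O)CP(=O)(OCC)OCC | intermediate
8 | (5S,6S)-5-methyl-5-(4-methylpent-3-en-1-yl)-6-[(trimethylsilyl)ethynyl]cyclohept-2-en-1-one (not isolated) | O=C1C=CC[C@](C)(CCC=C(C)C)[C@@H](C#C[Si](C)(C)C)C1 | intermediate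
9 | (5S,6S)-6-ethynyl-5-methyl-5-(4-methylpent-3-en-1-yl)cyclohept-2-en-1-one | O=C1C=CC[C@](C)(CCC=C(C)C)[C@@H](C#C)C1 | intermediate
10 | (5S,6S)-6-ethynyl-5-methyl-7-methylidene-5-(4-methylpent-3-en-1-yl)cyclohept-2-en-1-one | O=C1C=CC[C@](C)(CCC=C(C)C)[C@@H](C#C)C1=C | intermediate
11 | acetaldehyde | CC=O | starting material
12 | (5S,6S,7R)-6-ethynyl-5-methyl-5-(4-methylpent-3-en-1-yl)-7-(2-oxopropyl)cyclohept-2-en-1-one | CC(=O)C[C@H]1C(=O)C=CC[C@](C)(CCC=C(C)C)[C@H]1C#C | intermediate
13 | (5S,6S,7R)-6-ethynyl-2-(hydroxymethyl)-5-methyl-5-(4-methylpent-3-en-1-yl)-7-(2-oxopropyl)cyclohept-2-en-1-one | CC(=O)C[C@H]1C(=O)C(CO)=CC[C@](C)(CCC=C(C)C)[C@H]1C#C | intermediate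
14 | 3-methylbut-2-enoic acid | CC(C)=CC(=O)O | starting material
15 | (5S,6S,7R)-2-(hydroxymethyl)-5-methyl-5-(4-methylpent-3-en-1-yl)-6-[(Z)-2-(3-methylbut-2-enoyloxy)ethenyl]-7-(2-oxopropyl)cyclohept-2-en-1-one | CC(=O)C[C@H]1C(=O)C(CO)=CC[C@](C)(CCC=C(C)C)[C@H]1/C=C\OC(=O)C=C(C)C | intermediate
16 | (5S,6S,7R)-5-[(2E)-4-hydroperoxy-4-methylpent-2-en-1-yl]-2-(hydroxymethyl)-5-methyl-6-[(Z)-2-(3-methylbut-2-enoyloxy)ethenyl]-7-(2-oxopropyl)cyclohept-2-en-1-one | CC(=O)C[C@H]1C(=O)C(CO)=CC[C@](C)(C/C=C/C(C)(C)OO)[C@H]1/C=C\OC(=O)C=C(C)C | target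

**Step count and risks**
Total steps: 9. Longest linear sequence: 9 (steps 1 to 9).

Steps most likely to fail:

Step 2 (the proposed new carbene-catalysed addition). Likely failure modes are β-protonation of the hindered homoenolate (giving the saturated methyl ester of the enal), aldol/lactonisation to a cyclopentene, and E/Z scrambling of neral. Fallback by known chemistry, setting out from 4 and returning at 7. Iminium-catalysed Michael addition of nitromethane to 4 with the diphenylprolinol trimethylsilyl ether enantiomer that gives the S centre yields (3S)-3,7-dimethyl-3-(nitromethyl)oct-6-enal F1. Acetalisation (HC(OMe)3, MeOH, cat. TsOH) gives (6S)-8,8-dimethoxy-2,6-dimethyl-6-(nitromethyl)oct-2-ene F2. A buffered Nef reaction (NaOMe, then TiCl3, NH4OAc, aq. MeOH) gives (2S)-2-(2,2-dimethoxyethyl)-2,6-dimethylhept-5-enal F3. Horner–Wadsworth–Emmons olefination with 2 (LiCl, i-Pr2NEt, MeCN) gives diethyl [(3E,5S)-7,7-dimethoxy-5-methyl-5-(4-methylpent-3-en-1-yl)-2-oxohept-3-en-1-yl]phosphonate F4. Binaphthol-catalysed conjugate alkynylation with diisopropyl [(trimethylsilyl)ethynyl]boronate (the 3,3'-diiodo-1,1'-bi-2-naphthol enantiomer that gives the 4S centre, CH2Cl2) gives diethyl [(4S,5S)-7,7-dimethoxy-5-methyl-5-(4-methylpent-3-en-1-yl)-2-oxo-4-[(trimethylsilyl)ethynyl]heptyl]phosphonate F5. Mild acetal hydrolysis (pyridinium tosylate, acetone–water) then gives 7.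

Step 6 (Stetter addition and C7 configuration). The risks are a poor facial preference in the protonation and epimerisation of C7 by the amine base. Fallback setting out from 9 and returning at 12. Double deprotonation of 9 (LDA, 2.2 equiv, THF, −78 °C; the alkyne C–H is removed as well) and C-alkylation of the cross-conjugated enolate with 3-bromo-2-methoxyprop-1-ene gives mainly the trans compound (5S,6S,7S)-6-ethynyl-7-(2-methoxyprop-2-en-1-yl)-5-methyl-5-(4-methylpent-3-en-1-yl)cyclohept-2-en-1-one F6. Renewed deprotonation (LDA, −78 °C) and kinetic protonation from the less hindered face with 2,6-di-tert-butyl-4-methylphenol inverts C7 to (5S,6S,7R)-6-ethynyl-7-(2-methoxyprop-2-en-1-yl)-5-methyl-5-(4-methylpent-3-en-1-yl)cyclohept-2-en-1-one F7. Oxalic acid in wet THF then hydrolyses the enol ether to 12.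

Step 9 (regiochemistry of the ene reaction). Trisubstituted alkenes of this type give close to 1:1 tertiary and secondary hydroperoxides, so at best about half of the material is the target. Fallback setting out from 15 and returning at 16. Hydroxyselenenylation of the trisubstituted alkene with N-(phenylselanyl)phthalimide in wet CH2Cl2 (cat. camphorsulfonic acid) gives (5S,6S,7R)-5-[4-hydroxy-4-methyl-3-(phenylselanyl)pentyl]-2-(hydroxymethyl)-5-methyl-6-[(Z)-2-(3-methylbut-2-enoyloxy)ethenyl]-7-(2-oxopropyl)cyclohept-2-en-1-one F8 (both epimers at the selenium-bearing carbon). Oxidation (H2O2, pyridine, CH2Cl2) and selenoxide syn-elimination away from the carbinol gives (5S,6S,7R)-5-[(2E)-4-hydroxy-4-methylpent-2-en-1-yl]-2-(hydroxymethyl)-5-methyl-6-[(Z)-2-(3-methylbut-2-enoyloxy)ethenyl]-7-(2-oxopropyl)cyclohept-2-en-1-one F9. Acid-catalysed perhydrolysis of the tertiary allylic alcohol (50% H2O2, cat. H2SO4, Et2O, 0 °C) then gives 16.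

**Further compounds**
F1 | step 2 | (3S)-3,7-dimethyl-3-(nitromethyl)oct-6-enal | O=CC[C@](C)(CCC=C(C)C)C[N+](=O)[O-]
F2 | step 2 | (6S)-8,8-dimethoxy-2,6-dimethyl-6-(nitromethyl)oct-2-ene | COC(OC)C[C@](C)(CCC=C(C)C)C[N+](=O)[O-]
F3 | step 2 | (2S)-2-(2,2-dimethoxyethyl)-2,6-dimethylhept-5-enal | COC(OC)C[C@](C)(CCC=C(C)C)C=O
F4 | step 2 | diethyl [(3E,5S)-7,7-dimethoxy-5-methyl-5-(4-methylpent-3-en-1-yl)-2-oxohept-3-en-1-yl]phosphonate | COC(OC)C[C@](C)(CCC=C(C)C)/C=C/C(=O)CP(=O)(OCC)OCC
F5 | step 2 | diethyl [(4S,5S)-7,7-dimethoxy-5-methyl-5-(4-methylpent-3-en-1-yl)-2-oxo-4-[(trimethylsilyl)ethynyl]heptyl]phosphonate | COC(OC)C[C@](C)(CCC=C(C)C)[C@@H](C#C[Si](C)(C)C)CC(=O)CP(=O)(OCC)OCC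
F6 | step 6 | (5S,6S,7S)-6-ethynyl-7-(2-methoxyprop-2-en-1-yl)-5-methyl-5-(4-methylpent-3-en-1-yl)cyclohept-2-en-1-one | COC(=C)C[C@@H]1C(=O)C=CC[C@](C)(CCC=C(C)C)[C@H]1C#C
F7 | step 6 | (5S,6S,7R)-6-ethynyl-7-(2-methoxyprop-2-en-1-yl)-5-methyl-5-(4-methylpent-3-en-1-yl)cyclohept-2-en-1-one | COC(=C)C[C@H]1C(=O)C=CC[C@](C)(CCC=C(C)C)[C@H]1C#C
F8 | step 9 | (5S,6S,7R)-5-[4-hydroxy-4-methyl-3-(phenylselanyl)pentyl]-2-(hydroxymethyl)-5-methyl-6-[(Z)-2-(3-methylbut-2-enoyloxy)ethenyl]-7-(2-oxopropyl)cyclohept-2-en-1-one | CC(=O)C[C@H]1C(=O)C(CO)=CC[C@](C)(CCC([Se]c2ccccc2)C(C)(C)O)[C@H]1/C=C\OC(=O)C=C(C)C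
F9 | step 9 | (5S,6S,7R)-5-[(2E)-4-hydroxy-4-methylpent-2-en-1-yl]-2-(hydroxymethyl)-5-methyl-6-[(Z)-2-(3-methylbut-2-enoyloxy)ethenyl]-7-(2-oxopropyl)cyclohept-2-en-1-one | CC(=O)C[C@H]1C(=O)C(CO)=CC[C@](C)(C/C=C/C(C)(C)O)[C@H]1/C=C\OC(=O)C=C(C)C
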